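**Retrosynthetic overview** (numbering: O1 and C2–C5 in the butenolide ring, C6–C14 along the chain, then furan ring A (2,4-disubstituted) and furan ring B (3-substituted))
1. The strategy rests on C7: it carries CH3, C6 and the C8 methylene, and C8 is bonded to the sp2 carbon C9. This is the CH3–CH(B)–CH2–alkenyl pattern that a vinylboron conjunctive coupling delivers.
2. C5=C6 is cut by aldol/dehydration with the O-methyl tetronate, and C6–C7 by one-carbon Matteson homologation of a C7 boronic ester.
3. C7–CH3 and C8–C9 are cut together into MeLi, vinylB(pin) and the (9E,11E)-dienyl bromide.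
4. The dienyl bromide comes from the bis-furan propanal (Wittig, then Takai–Utimoto); the bis-furan comes from 3-bromofuran, 4-bromofuran-2-carbaldehyde and a B-alkyl Suzuki coupling.
5. Rings: both furans are bought; the butenolide is the only ring made (step 11, from ethyl 2-methylacetoacetate) and is joined last.

Key step: step 7

Remark on the chemistry: the antipode of the ferrocenyl bisphosphine in step 7 is taken to be the one that gives (S) at C7; the sense of induction would be checked on a small scale and the other antipode used if needed. Anhydrous CrBr2 is assumed to be used as the purchased salt.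

**Step 1**
Reactants: 1 3-bromofuran; 3 4-bromofuran-2-carbaldehyde
Product: 4 (4-bromofuran-2-yl)(furan-3-yl)methanol (racemic), via furan-3-yllithium 2 (not isolated)
Conditions: n-BuLi, THF, −78 °C; then 3, −78 °C; H2O quench
Reagents that add atoms: none
Why: Bromine–lithium exchange gives furan-3-yllithium, which is configurationally stable at −78 °C and adds 1,2 to the aldehyde faster than it exchanges with the ring bromide of 3; the carbinol centre forms racemic and is removed in step 2.

**Step 2**
Reactants: 4 (4-bromofuran-2-yl)(furan-3-yl)methanol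
Product: 5 4-bromo-2-(furan-3-ylmethyl)furan
Conditions: Et3SiH (3 equiv), CF3CO2H (3 equiv), CH2Cl2, −20 → 0 °C
Reagents that add atoms: none
Why: Ionic hydrogenation, in which acid ionises the doubly heteroaryl-stabilised carbinol and the furfuryl cation is trapped by hydride from the silane, while the bromine on ring A damps acid-induced oligomerisation.

**Step 3**
Reactants: 5 4-bromo-2-(furan-3-ylmethyl)furan; 6 3,3-diethoxyprop-1-ene
Product: 8 4-(3,3-diethoxypropyl)-2-(furan-3-ylmethyl)furan, via 9-(3,3-diethoxypropyl)-9-borabicyclo[3.3.1]nonane 7 (not isolated)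
Conditions: 6, 9-BBN, THF, 0 °C → rt; then 5, PdCl2(dppf) (5 mol%; dppf = 1,1'-bis(diphenylphosphino)ferrocene), 3 M aq. K3PO4, DMF, 60 °C
Reagents that add atoms: none
Why: Anti-Markovnikov hydroboration followed by B-alkyl Suzuki–Miyaura coupling at the ring-A C–Br bond installs C12–C14 with the aldehyde masked as a base-stable acetal.

**Step 4**
Reactants: 8 4-(3,3-diethoxypropyl)-2-(furan-3-ylmethyl)furan
Product: 9 3-[5-(furan-3-ylmethyl)furan-3-yl]propanal
Conditions: p-TsOH·H2O (cat.), acetone/H2O (10:1), rt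
Reagents that add atoms: water, O
Why: Acid-catalysed acetal hydrolysis of an aliphatic diethyl acetal proceeds under conditions mild enough to leave the 2-alkylfurans intact.

**Step 5**
Reactants: 9 3-[5-(furan-3-ylmethyl)furan-3-yl]propanal; 10 2-(triphenylphosphoranylidene)propanal
Product: 11 (2E)-5-[5-(furan-3-ylmethyl)furan-3-yl]-2-methylpent-2-enal
Conditions: toluene, 90 °C
Reagents that add atoms: none
Why: Wittig reaction of a stabilised formyl ylide with an aliphatic aldehyde is under thermodynamic control and should give the E trisubstituted enal (C11=C12), the ylide reacting only slowly with the conjugated product.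

**Step 6**
Reactants: 11 (2E)-5-[5-(furan-3-ylmethyl)furan-3-yl]-2-methylpent-2-enal
Product: 12 4-[(3E,5E)-6-bromo-4-methylhexa-3,5-dien-1-yl]-2-(furan-3-ylmethyl)furan
Conditions: CrBr2 (6 equiv), CHBr3 (2 equiv), THF, 0 °C → rt
Reagents that add atoms: bromoform, BrC(Br)Br
Why: Takai–Utimoto olefination, in which a geminal dichromium bromocarbenoid adds 1,2 to the enal and eliminates to the E bromoalkene (C9=C10), the all-bromide reagent excluding halogen scrambling.

**Step 7**
Reactants: 12 4-[(3E,5E)-6-bromo-4-methylhexa-3,5-dien-1-yl]-2-(furan-3-ylmethyl)furan; 13 vinylboronic acid pinacol ester; 14 methyllithium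
Product: 16 2-[(2S,4E,6E)-9-[5-(furan-3-ylmethyl)furan-3-yl]-6-methylnona-4,6-dien-2-yl]-4,4,5,5-tetramethyl-1,3,2-dioxaborolane, via lithium methyl(vinyl)pinacolatoborate 15 (not isolated)
Conditions: 13, MeLi, Et2O, 0 °C → rt, evaporate; then 12, Pd(OAc)2 (3 mol%), MandyPhos-type ligand 1,1'-bis[bis(3,5-dimethylphenyl)phosphino]-2,2'-bis[(dimethylamino)(phenyl)methyl]ferrocene (3.6 mol%, single antipode), NaOTf (2 equiv), THF, 60 °C
Reagents that add atoms: none
Why: MeLi adds to boron of 13 to give the four-coordinate borate 15, while zerovalent palladium inserts into the C9–Br bond of 12 with retention and NaOTf removes bromide as NaBr, leaving a cationic dienylpalladium complex that binds the vinyl group of 15. This π-activation triggers a 1,2-shift of methyl from boron to C7 anti to palladium (new C7–CH3 bond, palladium on C8), and C(sp3)–C(sp2) reductive elimination then forms C8–C9, so that three components are joined and boron stays on C7. The closest known reaction type is the palladium-catalysed enantioselective conjunctive cross-coupling of vinylboron ate complexes with aryl and alkenyl bromides or triflates. No ring is closed. The C7 stereocentre is set by the chiral bisphosphine on palladium, which selects one enantiotopic face of the bound vinylborate, and the stereospecific anti migration turns that choice into (S)-C7. The step needs the metallate shift to outrun direct Suzuki-type transfer of vinyl or methyl and β-hydride elimination, which the wide-bite-angle ligand, the halide scavenger and the single C–halogen bond of 12 should secure, and the 9E,11E geometry is kept because oxidative addition and reductive elimination are stereoretentive.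

**Step 8**
Reactants: 16 2-[(2S,4E,6E)-9-[5-(furan-3-ylmethyl)furan-3-yl]-6-methylnona-4,6-dien-2-yl]-4,4,5,5-tetramethyl-1,3,2-dioxaborolane
Product: 18 2-[(2R,4E,6E)-9-[5-(furan-3-ylmethyl)furan-3-yl]-2,6-dimethylnona-4,6-dien-1-yl]-4,4,5,5-tetramethyl-1,3,2-dioxaborolane, via chloromethyl borate complex 17 (not isolated)
Conditions: BrCH2Cl (3 equiv), n-BuLi (2.5 equiv), THF, −78 °C → rt
Reagents that add atoms: bromochloromethane, ClCBr
Why: Matteson homologation, in which chloromethyllithium generated at −78 °C adds to boron and the C7 group migrates to the CH2 carbon with loss of chloride and retention at C7 (the descriptor changes to R only through the priority rules), creating C6–C7.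

**Step 9**
Reactants: 18 2-[(2R,4E,6E)-9-[5-(furan-3-ylmethyl)furan-3-yl]-2,6-dimethylnona-4,6-dien-1-yl]-4,4,5,5-tetramethyl-1,3,2-dioxaborolane
Product: 19 (2S,4E,6E)-9-[5-(furan-3-ylmethyl)furan-3-yl]-2,6-dimethylnona-4,6-dien-1-ol
Conditions: 30% H2O2, 3 M NaOH, THF, 0 °C → rt
Reagents that add atoms: hydrogen peroxide, OO
Why: Oxidation of the C–B bond by hydroperoxide through a 1,2-shift from boron to oxygen leaves C7 untouched, and basic peroxide does not attack furans or unactivated alkenes.

**Step 10**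
Reactants: 19 (2S,4E,6E)-9-[5-(furan-3-ylmethyl)furan-3-yl]-2,6-dimethylnona-4,6-dien-1-ol
Product: 20 (2S,4E,6E)-9-[5-(furan-3-ylmethyl)furan-3-yl]-2,6-dimethylnona-4,6-dienal
Conditions: Dess–Martin periodinane, NaHCO3, CH2Cl2, 0 °C → rt; used at once
Reagents that add atoms: none
Why: Buffered Dess–Martin oxidation is neutral and fast, so the α-stereocentre C7 of the aldehyde should not epimerise and the furans and diene are left alone.

**Step 11**
Reactants: 21 ethyl 2-methyl-3-oxobutanoate
Product: 23 4-hydroxy-3-methylfuran-2(5H)-one, via ethyl 4-bromo-2-methyl-3-oxobutanoate 22 (not isolated)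
Conditions: Br2, CHCl3, 0 °C → rt, 16 h; concentrate; neat, 110 °C
Reagents that add atoms: none
Why: Bromination of the β-keto ester followed by HBr-mediated migration of bromine to the terminal carbon gives 22, whose ester carbonyl oxygen displaces bromide in a five-membered lactonisation with loss of bromoethane, the classical tetronic acid synthesis.

**Step 12**
Reactants: 23 4-hydroxy-3-methylfuran-2(5H)-one
Product: 24 4-methoxy-3-methylfuran-2(5H)-one
Conditions: Me2SO4, K2CO3, acetone, reflux
Reagents that add atoms: dimethyl sulfate, COS(=O)(=O)OC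
Why: O-Alkylation of the vinylogous acid with a hard methylating agent is favoured, C3 being already substituted.

**Step 13**
Reactants: 24 4-methoxy-3-methylfuran-2(5H)-one; 20 (2S,4E,6E)-9-[5-(furan-3-ylmethyl)furan-3-yl]-2,6-dimethylnona-4,6-dienal
Product: 26 5-[(2S,4E,6E)-9-[5-(furan-3-ylmethyl)furan-3-yl]-1-hydroxy-2,6-dimethylnona-4,6-dien-1-yl]-4-methoxy-3-methylfuran-2(5H)-one, via lithium 4-methoxy-3-methylfuran-2-olate 25 (not isolated)
Conditions: LiN(i-Pr)2, THF, −78 °C; then 20, −78 °C; AcOH quench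
Reagents that add atoms: none
Why: Deprotonation at C5 gives an aromatic furanolate that undergoes aldol addition through C5 to the aldehyde; the new C5 and C6 centres form as a mixture that step 14 erases, and the weakly basic furanolate should not enolise the aldehyde at C7.

**Step 14**
Reactants: 26 5-[(2S,4E,6E)-9-[5-(furan-3-ylmethyl)furan-3-yl]-1-hydroxy-2,6-dimethylnona-4,6-dien-1-yl]-4-methoxy-3-methylfuran-2(5H)-one
Product: 28 (5Z)-5-[(2S,4E,6E)-9-[5-(furan-3-ylmethyl)furan-3-yl]-2,6-dimethylnona-4,6-dien-1-ylidene]-4-methoxy-3-methylfuran-2(5H)-one, via mesylate 27 (not isolated)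
Conditions: MsCl, Et3N, CH2Cl2, 0 °C; then DBU, rt
Reagents that add atoms: none
Why: Mesylation and E1cB elimination through the C5 furanolate give the 5-ylidene butenolide, the Z isomer being favoured because the C6 substituent then avoids the C4 methoxy group (allylic 1,3-strain in the E isomer).

**Step 15**
Reactants: 28 (5Z)-5-[(2S,4E,6E)-9-[5-(furan-3-ylmethyl)furan-3-yl]-2,6-dimethylnona-4,6-dien-1-ylidene]-4-methoxy-3-methylfuran-2(5H)-one
Product: 29 (5Z)-5-[(2S,4E,6E)-9-[5-(furan-3-ylmethyl)furan-3-yl]-2,6-dimethylnona-4,6-dien-1-ylidene]-4-hydroxy-3-methylfuran-2(5H)-one (CNP0222779.1)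
Conditions: NaSPr (3 equiv), DMF, rt; cold 0.5 M HCl work-up
Reagents that add atoms: none
Why: Thiolate SN2 dealkylation at the O-methyl carbon of the vinylogous carbonate releases the stabilised tetronate anion, which is no longer a conjugate acceptor and gives the tetronic acid on acidification.

**Compound list**
1 | 3-bromofuran | Brc1ccoc1 | starting material
2 | furan-3-yllithium | [Li]c1ccoc1 | intermediate
3 | 4-bromofuran-2-carbaldehyde | O=Cc1cc(Br)co1 | starting material
4 | (4-bromofuran-2-yl)(furan-3-yl)methanol (racemic) | OC(c1ccoc1)c1cc(Br)co1 | intermediate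
5 | 4-bromo-2-(furan-3-ylmethyl)furan | Brc1coc(Cc2ccoc2)c1 | intermediate
6 | 3,3-diethoxyprop-1-ene (acrolein diethyl acetal) | C=CC(OCC)OCC | starting material
7 | 9-(3,3-diethoxypropyl)-9-borabicyclo[3.3.1]nonane | CCOC(CCB1C2CCCC1CCC2)OCC | intermediate
8 | 4-(3,3-diethoxypropyl)-2-(furan-3-ylmethyl)furan | CCOC(CCc1coc(Cc2ccoc2)c1)OCC | intermediate
9 | 3-[5-(furan-3-ylmethyl)furan-3-yl]propanal | O=CCCc1coc(Cc2ccoc2)c1 | intermediate
10 | 2-(triphenylphosphoranylidene)propanal | CC(C=O)=P(c1ccccc1)(c1ccccc1)c1ccccc1 | starting material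
11 | (2E)-5-[5-(furan-3-ylmethyl)furan-3-yl]-2-methylpent-2-enal | O=C/C(C)=C/CCc1coc(Cc2ccoc2)c1 | intermediate
12 | 4-[(3E,5E)-6-bromo-4-methylhexa-3,5-dien-1-yl]-2-(furan-3-ylmethyl)furan | Br/C=C/C(C)=C/CCc1coc(Cc2ccoc2)c1 | intermediate
13 | vinylboronic acid pinacol ester | C=CB1OC(C)(C)C(C)(C)O1 | starting material
14 | methyllithium | [Li]C | starting material
15 | lithium methyl(vinyl)pinacolatoborate | [Li+].C=C[B-]1(C)OC(C)(C)C(C)(C)O1 | intermediate
16 | 2-[(2S,4E,6E)-9-[5-(furan-3-ylmethyl)furan-3-yl]-6-methylnona-4,6-dien-2-yl]-4,4,5,5-tetramethyl-1,3,2-dioxaborolane | CC1(C)OB(OC1(C)C)[C@@H](C)C/C=C/C(C)=C/CCc1coc(Cc2ccoc2)c1 | intermediate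
17 | lithium (chloromethyl)borate complex of 16 | [Li+].ClC[B-]1(OC(C)(C)C(C)(C)O1)[C@@H](C)C/C=C/C(C)=C/CCc1coc(Cc2ccoc2)c1 | intermediate
18 | 2-[(2R,4E,6E)-9-[5-(furan-3-ylmethyl)furan-3-yl]-2,6-dimethylnona-4,6-dien-1-yl]-4,4,5,5-tetramethyl-1,3,2-dioxaborolane | CC1(C)OB(OC1(C)C)C[C@@H](C)C/C=C/C(C)=C/CCc1coc(Cc2ccoc2)c1 | intermediate
19 | (2S,4E,6E)-9-[5-(furan-3-ylmethyl)furan-3-yl]-2,6-dimethylnona-4,6-dien-1-ol | OC[C@@H](C)C/C=C/C(C)=C/CCc1coc(Cc2ccoc2)c1 | intermediate
20 | (2S,4E,6E)-9-[5-(furan-3-ylmethyl)furan-3-yl]-2,6-dimethylnona-4,6-dienal | O=C[C@@H](C)C/C=C/C(C)=C/CCc1coc(Cc2ccoc2)c1 | intermediate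
21 | ethyl 2-methyl-3-oxobutanoate (ethyl 2-methylacetoacetate) | CCOC(=O)C(C)C(C)=O | starting material
22 | ethyl 4-bromo-2-methyl-3-oxobutanoate | CCOC(=O)C(C)C(=O)CBr | intermediate
23 | 4-hydroxy-3-methylfuran-2(5H)-one (3-methyltetronic acid) | CC1=C(O)COC1=O | intermediate
24 | 4-methoxy-3-methylfuran-2(5H)-one | COC1=C(C)C(=O)OC1 | intermediate
25 | lithium 4-methoxy-3-methylfuran-2-olate | COc1coc(O[Li])c1C | intermediate
26 | 5-[(2S,4E,6E)-9-[5-(furan-3-ylmethyl)furan-3-yl]-1-hydroxy-2,6-dimethylnona-4,6-dien-1-yl]-4-methoxy-3-methylfuran-2(5H)-one (mixture at C5 and C6) | COC1=C(C)C(=O)OC1C(O)[C@@H](C)C/C=C/C(C)=C/CCc1coc(Cc2ccoc2)c1 | intermediate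
27 | methanesulfonate of 26 | COC1=C(C)C(=O)OC1C(OS(C)(=O)=O)[C@@H](C)C/C=C/C(C)=C/CCc1coc(Cc2ccoc2)c1 | intermediate
28 | (5Z)-5-[(2S,4E,6E)-9-[5-(furan-3-ylmethyl)furan-3-yl]-2,6-dimethylnona-4,6-dien-1-ylidene]-4-methoxy-3-methylfuran-2(5H)-one | CC1=C(OC)/C(=C/[C@@H](C)C/C=C/C(C)=C/CCc2coc(Cc3ccoc3)c2)OC1=O | intermediate
29 | (5Z)-5-[(2S,4E,6E)-9-[5-(furan-3-ylmethyl)furan-3-yl]-2,6-dimethylnona-4,6-dien-1-ylidene]-4-hydroxy-3-methylfuran-2(5H)-one | CC1=C(O)/C(=C/[C@@H](C)C/C=C/C(C)=C/CCc2coc(Cc3ccoc3)c2)OC1=O | target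

**Step count**
Total: 15 steps. Longest linear sequence: 13 steps (steps 1–10, then 13–15, from 3-bromofuran); the tetronate branch (steps 11–12) joins at step 13.

**Steps most likely to fail**

Step 7. Methyl is a reluctant migrating group, so direct Suzuki-type transfer of vinyl or methyl to the dienylpalladium intermediate may overtake the metallate shift, and the facial selectivity at C7 may fall short. A first remedy inside the step would be a bulkier diol on boron. The fallback sets out from 12 and comes back at 19, with the C7 centre bought instead of made. Commercial (R)-3-bromo-2-methylpropan-1-ol (OC[C@@H](C)CBr) is silylated (TBSCl, imidazole, DMF) to tert-butyl[(2R)-3-bromo-2-methylpropoxy]dimethylsilane F1. Zinc insertion (Zn dust, cat. I2, DMA, 70 °C) gives [(2R)-3-(tert-butyldimethylsilyloxy)-2-methylpropyl]zinc bromide F2. Negishi coupling of F2 with 12 (Pd(OAc)2, SPhos, THF/DMA, rt) forms C8–C9 with retention of the 9E geometry and gives tert-butyl{[(2S,4E,6E)-9-[5-(furan-3-ylmethyl)furan-3-yl]-2,6-dimethylnona-4,6-dien-1-yl]oxy}dimethylsilane F3. Bu4NF in THF then releases 19.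

Step 15. Reversible conjugate addition of thiolate at C6 and base-induced isomerisation of the 5-ylidene may erode the Z geometry or consume material before the methyl group is removed. The fallback sets out from 23 (with 20) and comes back at 29, replacing the methyl ether by an allyl ether that is removed without a nucleophile at sulfur. Mitsunobu O-allylation of 23 (allyl alcohol, PPh3, DIAD, THF) gives 3-methyl-4-(prop-2-en-1-yloxy)furan-2(5H)-one F4. LiN(i-Pr)2 at −78 °C gives lithium 3-methyl-4-(prop-2-en-1-yloxy)furan-2-olate F5, which adds to 20 to give the aldol adduct F6. MsCl/Et3N gives the methanesulfonate F7, and DBU gives the (5Z)-ylidene allyl ether F8. Pd(PPh3)4 (cat.) with morpholine in THF at rt transfers the allyl group to the amine (Tsuji–Trost deallylation), and mild acidification gives 29.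

Step 6. Geometric control in the olefination of the α-branched enal may be incomplete, and the strongly reducing medium may partly remove bromine from the product. The fallback sets out from 11 and comes back at 12, letting an alkyne hydrometallation fix the C9=C10 geometry. Lithiated trimethylsilyldiazomethane (Me3SiCHN2, n-BuLi, THF, −78 °C → rt; Colvin rearrangement) converts 11 to 2-(furan-3-ylmethyl)-4-[(3E)-4-methylhex-3-en-5-yn-1-yl]furan F9. Syn hydrozirconation with Cp2Zr(H)Cl (THF, rt) gives the (1E,3E)-dienylzirconocene chloride F10, and NBS at 0 °C cleaves the C–Zr bond with retention to give 12.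

**Further compounds**
F1 | step 7 | tert-butyl[(2R)-3-bromo-2-methylpropoxy]dimethylsilane | CC(C)(C)[Si](C)(C)OC[C@@H](C)CBr
F2 | step 7 | [(2R)-3-(tert-butyldimethylsilyloxy)-2-methylpropyl]zinc bromide | CC(C)(C)[Si](C)(C)OC[C@@H](C)C[Zn]Br
F3 | step 7 | tert-butyl{[(2S,4E,6E)-9-[5-(furan-3-ylmethyl)furan-3-yl]-2,6-dimethylnona-4,6-dien-1-yl]oxy}dimethylsilane | CC(C)(C)[Si](C)(C)OC[C@@H](C)C/C=C/C(C)=C/CCc1coc(Cc2ccoc2)c1
F4 | step 15 | 3-methyl-4-(prop-2-en-1-yloxy)furan-2(5H)-one | C=CCOC1=C(C)C(=O)OC1
F5 | step 15 | lithium 3-methyl-4-(prop-2-en-1-yloxy)furan-2-olate | C=CCOc1coc(O[Li])c1C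
F6 | step 15 | 5-[(2S,4E,6E)-9-[5-(furan-3-ylmethyl)furan-3-yl]-1-hydroxy-2,6-dimethylnona-4,6-dien-1-yl]-3-methyl-4-(prop-2-en-1-yloxy)furan-2(5H)-one | C=CCOC1=C(C)C(=O)OC1C(O)[C@@H](C)C/C=C/C(C)=C/CCc1coc(Cc2ccoc2)c1
F7 | step 15 | methanesulfonate of F6 | C=CCOC1=C(C)C(=O)OC1C(OS(C)(=O)=O)[C@@H](C)C/C=C/C(C)=C/CCc1coc(Cc2ccoc2)c1
F8 | step 15 | (5Z)-5-[(2S,4E,6E)-9-[5-(furan-3-ylmethyl)furan-3-yl]-2,6-dimethylnona-4,6-dien-1-ylidene]-3-methyl-4-(prop-2-en-1-yloxy)furan-2(5H)-one | CC1=C(OCC=C)/C(=C/[C@@H](C)C/C=C/C(C)=C/CCc2coc(Cc3ccoc3)c2)OC1=O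
F9 | step 6 | 2-(furan-3-ylmethyl)-4-[(3E)-4-methylhex-3-en-5-yn-1-yl]furan | C#C/C(C)=C/CCc1coc(Cc2ccoc2)c1
F10 | step 6 | chlorobis(cyclopentadienyl)[(1E,3E)-6-[5-(furan-3-ylmethyl)furan-3-yl]-3-methylhexa-1,3-dien-1-yl]zirconium | Cl[Zr](/C=C/C(C)=C/CCc1coc(Cc2ccoc2)c1)(C1C=CC=C1)C1C=CC=C1
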